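**Conventions.** The terpene part uses caryophyllane numbering: C1 and C9 are the cyclobutane ring-fusion carbons, C10 the cyclobutane CH2, C11 the CMe2 carbon, C8 the carbon bearing the exocyclic methylene, then C7, C6, C5 (bears C1′), C4 (bears O and CH3), C3, C2. C1′ is the CHPh carbon. Ring A uses chroman numbering (C4a, C5–C8, C8a). Ring A is the arene, ring B the pyran, ring C the nine-membered ring, ring D the cyclobutane. Compounds are numbered 1–27.

**Assumption.** The antipode of the oxazaborolidine in step 1 is the one that gives (1S,6S)-3. The C4a epimers of 17–19 are carried as a mixture, because C4a becomes sp2 in 20.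

## Analysis of the target

The target is a tetracycle. A fully substituted phloroglucinol dialdehyde (ring A) is fused to a dihydropyran (ring B). Ring B is trans-fused at C4–C5 to a nine-membered carbocycle (ring C) with an exocyclic methylene at C8, and ring C is trans-fused at C1–C9 to a gem-dimethylcyclobutane (ring D). There are five stereocentres: C1 (S), C9 (R), C4 (S, quaternary, O and CH3), C5 (R) and C1′ (S). The cyclobutane is antipodal to that of natural (−)-β-caryophyllene, so the terpene half cannot come from the chiral pool. On ring B, C3 and C6 are equatorial, the C4 methyl is axial and anti to H-5, and phenyl is equatorial with H-1′ anti to H-5. Relative to C1/C9, the C4/C5 pair is what a suprafacial addition to the exposed face of an (E)-4,5-alkene of this ring system would give. Sensitive sites are the methylidene next to a strained cyclobutane in a medium ring (acid causes transannular and ring-expansion chemistry), the tertiary alkyl aryl ether of an electron-poor phenol, the two salicylaldehyde units, and the doubly benzylic C1′–H. The hard parts are the nine-membered ring, the quaternary C4–O centre, the remote relation between rings D and B, and a hexasubstituted arene that cannot be formylated late under electrophilic conditions without endangering the terpene. The strategy rests on one feature: C6–C7–C8 of ring A with both formyl carbons is the carbon chain of a 3-oxopentanedioate, and C8a–C4a–C5 is a malonate-level unit that can sit on ring B with C8a keeping the ring oxygen.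

## Retrosynthetic reasoning

**27 ⇒ 23 (oxidation level).** Both formyl groups are taken back to the methyl esters of 23 through 26, 25 and 24. Hydride reduction of the free bis-salicylate is not used: a phenoxide next to a benzylic aluminate expels the oxygen as a quinone methide, which is reduced on to methyl. The phenols are therefore capped as allyl ethers (24), which come off at the end under neutral palladium catalysis. Acid-labile acetals were ruled out because of the methylidenecyclobutane and the tertiary aryl ether.

**23 ⇒ 20 + 21 (ring A, C8–C8a and C5–C6).** These two bonds separate a five-carbon piece, which is 21 as it stands, from the three-carbon piece C8a–C4a–C5 that stays on ring B. A lactone carbonyl at C8a would be opened by the carbanion. In 20 the same oxidation level is a ketene O,S-acetal whose thiomethyl group leaves, so ring B and C4 survive. The gain is the complete arene with both formyl carbons in one operation on the finished terpene. The forward reaction must join C8 to C8a with loss of thiolate and then acylate C6 with the C4a ester.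

**20 ⇒ 19 ⇒ 18 (C–S).** The S-methyl group is removed to the thionolactone 19, and the thiocarbonyl goes back to the lactone carbonyl of 18. The lactone must be thionated in preference to the acyclic ester.

**18 ⇒ 17 ⇒ 16 (C4–O).** The C4–O bond is cut to the 4-methylidene diester 16, with iodine as the electrophile that is later replaced by hydrogen. The bond is not made by adding a methyl nucleophile to ketone 15. Such a nucleophile would enter C4 anti to the C5–C6 ring bond and past H-5, and would put methyl where the target has oxygen. With 16 the ester oxygen uses that same trajectory, which gives the trans ring fusion.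

**16 ⇒ 15 ⇒ 12 + 13 (C4=CH2, then C5–C1′).** The methylidene goes back to the C4 ketone, which is needed to make C5 nucleophilic. Cutting C5–C1′ gives the enone 12 and the commercial acceptor 13. Conjugate reduction of 12 gives the C4–C5 enolate regiospecifically (C3 is not touched), and its Michael addition sets C5 and C1′ on the ring template.

**12 ⇒ 11 (C5=C6).** Ring C is opened at the enone double bond. This is the only ring bond whose alkene is consumed productively afterwards, and ring closure by metathesis gives the (Z)-enone.

**11 ⇒ 10 ⇒ 9 ⇒ 8 ⇒ 7 (side chains).** The vinyl ketone comes from a Weinreb amide (C4–C5). The 2-substituted 1,4-diene comes from allylation of the enol triflate of a methyl ketone (C7–C8), which also creates the C8 methylene. Both arms go back to the trans keto acid 7.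

**7 ⇒ 5 ⇒ 4 ⇒ 3 (ring cleavage).** The keto acid is the oxidative cleavage product of the trisubstituted cyclohexene 5, made from ketone 3 through its kinetic enol triflate 4. The methyl introduced here becomes the exocyclic methylene carbon. Cleavage frees the acetyl-bearing carbon (future C9), which is then equilibrated to trans.

**3 ⇒ 1 + 2 (ring D).** The cyclobutane comes from a catalyst-controlled [2+2] photocycloaddition. This sets C1 in either absolute sense, which the antipodal terpene series requires.

## Alternatives that were turned down

**Alternative 1:** Ring C is cut at C6–C7. The open-chain allylic bromide A2 already carries rings A, B and D. An α-sulfonyl carbanion at C6 alkylates the 2-substituted allyl bromide on C9 under high dilution and gives the sulfone A1.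
- For: carbanion alkylation is irreversible and free of alkene isomerisation, SN2 and SN2′ give the same constitution, and the C8 methylene is already in place. As a ring-C closure it is at least as dependable as the metathesis 11 → 12.
- Against: A2 needs C4, C5 and C1′ set on an open chain, remote from the cyclobutane and without a ring template. After the key step come desulfonylation, removal of two acetals under acid, and a double electrophilic formylation of the phloroglucinol next to the acid-sensitive methylidenecyclobutane and tertiary aryl ether.
- Comparison: the chosen route spends more steps on ring C, but delivers both formyl carbons at ester level with the arene and never exposes the terpene to formylating electrophiles.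

**Alternative 2:** Ring D is cut at C9–C10 and C1–C11. The ring-B-fused cyclononenone A4 is irradiated with isobutene 2, and the α-carbon is then equilibrated with base to give the trans-fused ketone A3.
- For: it is the shortest of the four. Two stereocentres and the quaternary carbon arrive in one step, and the trans fusion at C9 is thermodynamic.
- Against: C1 is fixed in the photochemical step only by the conformation of a nine-membered enone relative to the remote C4/C5 centres. Excited medium-ring (Z)-enones relax to strained (E)-isomers, which add alkenes without stereospecificity. Regiochemistry is not assured. The electron-rich arene and the doubly benzylic C1′–H can intercept the triplet. Late formylation is still needed.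
- Comparison: Alternative 2 is clearly better on step economy. The chosen route sets C1 with a chiral catalyst on the simplest enone and C9 by equilibration.

**Alternative 3:** Ring C is cut at C7–C8. The C5 vinyl group of A6 is hydroborated with a dialkylborane, and the alkylborane couples with the C8 alkenyl triflate under palladium catalysis to give A5.
- For: the hydroboration is chemoselective and the conditions are mild. The coupling closes the ring and creates the exocyclic methylene in one event. On ring closure this is as strong as or stronger than the metathesis used here, which only tolerates the methylene.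
- Against: as in Alternative 1, the fully substituted chroman with three stereocentres must be built on a chain remote from the cyclobutane. β-Hydride elimination and protodeboronation compete in a nine-membered closure. Acetal cleavage and double formylation follow.
- Comparison: the chosen strategy uses the nine-membered ring as the template for C5, C1′ and C4, and replaces the late formylation by the arene annulation.

Key step: step 16

## Route

Step 1
Reactants: 1 2-cyclohexen-1-one; 2 isobutene
Product: 3 (1S,6S)-7,7-dimethylbicyclo[4.2.0]octan-2-one (cis-fused)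
Conditions: 2 (excess), AlBr3-activated B-(2,4,6-trifluorophenyl)oxazaborolidine of an α,α-diarylprolinol (50 mol %), hν (366 nm), CH2Cl2, −75 °C; then basic Al2O3, rt
Reagents that add atoms: none
Why: Enantioselective Lewis-acid-catalysed [2+2] photocycloaddition of a cyclic enone; the catalyst-bound enone is the species excited at this wavelength, the aryl groups shield one enone face and so set the β-carbon (future C1), and the disubstituted alkene carbon bonds to the β-carbon (head-to-tail). The α-carbon (future C9) stays epimerisable, and alumina converges any trans-fused adduct on the cis ketone.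

Step 2
Reactants: 3 (1S,6S)-7,7-dimethylbicyclo[4.2.0]octan-2-one
Product: 4 (1S,6S)-7,7-dimethylbicyclo[4.2.0]oct-2-en-2-yl trifluoromethanesulfonate
Conditions: LiN(i-Pr)2, THF, −78 °C; PhNTf2, −78 → 0 °C
Reagents that add atoms: N-phenylbis(trifluoromethanesulfonimide), FC(F)(F)S(=O)(=O)N(c1ccccc1)S(=O)(=O)C(F)(F)F
Why: Kinetic deprotonation takes the CH2 hydrogen and not the ring-fusion methine, whose enolate would be an alkylidenecyclobutane; O-sulfonylation gives the enol triflate without touching a stereocentre.

Step 3
Reactants: 4 (1S,6S)-7,7-dimethylbicyclo[4.2.0]oct-2-en-2-yl trifluoromethanesulfonate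
Product: 5 (1S,6S)-2,7,7-trimethylbicyclo[4.2.0]oct-2-ene
Conditions: MeMgBr, Fe(acac)3 (5 mol %), THF/NMP, −30 → 0 °C
Reagents that add atoms: methylmagnesium bromide, C[Mg]Br
Why: Iron-catalysed Kumada-type cross-coupling of an alkenyl triflate with a methyl Grignard reagent; the new methyl carbon becomes the exocyclic methylene carbon of the target. The volatile hydrocarbon is carried on in solution.

Step 4
Reactants: 5 (1S,6S)-2,7,7-trimethylbicyclo[4.2.0]oct-2-ene
Product: 7 3-[(1S,4R)-4-acetyl-2,2-dimethylcyclobutyl]propanoic acid (trans), via cis-keto acid 6 (not isolated)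
Conditions: RuCl3·xH2O (2 mol %), NaIO4, MeCN/EtOAc/H2O, 0 °C → rt; crude acid: NaOMe, MeOH, rt; aq. HCl
Reagents that add atoms: sodium periodate, [Na+].[O-]I(=O)(=O)=O; water, O
Why: RuO4 generated in the flask cleaves the trisubstituted alkene to a methyl ketone and a carboxylic acid. Methoxide then equilibrates the acetyl-bearing carbon (future C9) through its enolate to the trans-1,2-disubstituted cyclobutane, the thermodynamically favoured isomer; the neighbouring carbon (future C1) is not acidic and keeps its configuration.

Step 5
Reactants: 7 3-[(1S,4R)-4-acetyl-2,2-dimethylcyclobutyl]propanoic acid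
Product: 8 3-[(1S,4R)-4-acetyl-2,2-dimethylcyclobutyl]-N-methoxy-N-methylpropanamide
Conditions: 1,1′-carbonyldiimidazole, CH2Cl2, rt; MeNH(OMe)·HCl
Reagents that add atoms: N,O-dimethylhydroxylamine hydrochloride, CNOC.Cl
Why: Acyl imidazolide formation and aminolysis give the Weinreb amide under conditions too weakly basic to enolise the ketone, so the trans relationship is kept.

Step 6
Reactants: 8 3-[(1S,4R)-4-acetyl-2,2-dimethylcyclobutyl]-N-methoxy-N-methylpropanamide
Product: 9 1-[(1R,2S)-2-{3-[methoxy(methyl)amino]-3-oxopropyl}-3,3-dimethylcyclobutyl]ethenyl trifluoromethanesulfonate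
Conditions: LiN(i-Pr)2 (1.05 equiv), THF, −78 °C; N-(5-chloropyridin-2-yl)bis(trifluoromethanesulfonimide), −78 → −20 °C
Reagents that add atoms: N-(5-chloropyridin-2-yl)bis(trifluoromethanesulfonimide), FC(F)(F)S(=O)(=O)N(c1ccc(Cl)cn1)S(=O)(=O)C(F)(F)F
Why: Kinetic enolisation occurs at the methyl group (less hindered than the cyclobutyl methine and far more acidic than the amide α-hydrogens), and O-triflation at low temperature gives the terminal enol triflate. C9 is not deprotonated and keeps its configuration.

Step 7
Reactants: 9 1-[(1R,2S)-2-{3-[methoxy(methyl)amino]-3-oxopropyl}-3,3-dimethylcyclobutyl]ethenyl trifluoromethanesulfonate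
Product: 10 3-[(1S,4R)-2,2-dimethyl-4-(penta-1,4-dien-2-yl)cyclobutyl]-N-methoxy-N-methylpropanamide
Conditions: allylSnBu3, Pd(PPh3)4 (5 mol %), LiCl, THF, 65 °C
Reagents that add atoms: allyltributylstannane, C=CC[Sn](CCCC)(CCCC)CCCC
Why: Stille coupling of an alkenyl triflate with an allylstannane forms C7–C8 and with it the 1,1-disubstituted C8 methylene. C9 is now allylic and can no longer epimerise.

Step 8
Reactants: 10 3-[(1S,4R)-2,2-dimethyl-4-(penta-1,4-dien-2-yl)cyclobutyl]-N-methoxy-N-methylpropanamide
Product: 11 5-[(1S,4R)-2,2-dimethyl-4-(penta-1,4-dien-2-yl)cyclobutyl]pent-1-en-3-one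
Conditions: CH2=CHMgBr, THF, −20 → 0 °C; inverse quench into cold 1 M HCl
Reagents that add atoms: vinylmagnesium bromide, C=C[Mg]Br
Why: The chelated tetrahedral adduct of the Weinreb amide stops at the ketone level; the inverse acidic quench keeps the liberated hydroxylamine from adding to the vinyl ketone.

Step 9
Reactants: 11 5-[(1S,4R)-2,2-dimethyl-4-(penta-1,4-dien-2-yl)cyclobutyl]pent-1-en-3-one
Product: 12 (1S,5Z,9R)-11,11-dimethyl-8-methylidenebicyclo[7.2.0]undec-5-en-4-one
Conditions: second-generation Hoveyda–Grubbs catalyst (10 mol %), 1,4-benzoquinone (20 mol %), toluene (1 mM), 80 °C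
Reagents that add atoms: none
Why: Ring-closing metathesis; the ruthenium carbene forms at the monosubstituted allyl terminus and closes onto the vinyl ketone, while the 1,1-disubstituted C8 methylene cannot close a ring of sensible size. The nine-membered ring takes the (Z)-enone, and the trans cyclobutane with three sp2 ring carbons keeps transannular strain moderate.

Step 10
Reactants: 12 (1S,5Z,9R)-11,11-dimethyl-8-methylidenebicyclo[7.2.0]undec-5-en-4-one; 13 dimethyl 2-benzylidenepropanedioate
Product: 15 dimethyl 2-[(R)-[(1S,5R,9R)-11,11-dimethyl-8-methylidene-4-oxobicyclo[7.2.0]undecan-5-yl](phenyl)methyl]propanedioate, via lithium enolate 14 (not isolated)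
Conditions: LiBH(s-Bu)3 (1.05 equiv), THF, −78 °C; 13, −78 → −20 °C; aq. NH4Cl
Reagents that add atoms: none
Why: Reductive Michael addition: conjugate hydride addition gives the C4–C5 enolate 14 regiospecifically (ring-cis, because a ring-trans enolate would be a (Z,E)-cyclonona-1,3-diene unit), and it adds to the arylidene malonate. C5 is set by attack on the peripheral face of the enolate in the trans-fused bicycle, and C1′ by the synclinal, lithium-bridged transition state of a cyclic enolate with an arylidene malonate, which places C6 and phenyl syn along the C4–C5–C1′ chain. C5 stays epimerisable, and both centres are treated as a risk below.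

Step 11
Reactants: 15 dimethyl 2-[(R)-[(1S,5R,9R)-11,11-dimethyl-8-methylidene-4-oxobicyclo[7.2.0]undecan-5-yl](phenyl)methyl]propanedioate
Product: 16 dimethyl 2-[(R)-[(1S,5R,9R)-11,11-dimethyl-4,8-dimethylidenebicyclo[7.2.0]undecan-5-yl](phenyl)methyl]propanedioate
Conditions: Zn, CH2Br2, TiCl4, THF/CH2Cl2, 0 °C → rt
Reagents that add atoms: dibromomethane, BrCBr
Why: Takai–Lombardo methylenation is non-basic, so the epimerisable C5, the acidic malonate and the retro-Michael pathway are left alone, and esters do not react.

Step 12
Reactants: 16 dimethyl 2-[(R)-[(1S,5R,9R)-11,11-dimethyl-4,8-dimethylidenebicyclo[7.2.0]undecan-5-yl](phenyl)methyl]propanedioate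
Product: 17 ring-B δ-lactone with C8a as lactone carbonyl, CO2CH3 at C4a (both epimers) and CH2I at C4; (1S,4S,5R,9R,1′R)
Conditions: I2 (3 equiv), MeCN, 0 °C → rt, dark; aq. Na2S2O3
Reagents that add atoms: iodine, II
Why: Iodolactonisation of a 1,1-disubstituted alkene by an ester oxygen (Markovnikov, 6-exo; the oxocarbenium ion is demethylated by iodide). C4 is set in a chair transition state with C6 and phenyl equatorial, H-5 syn to C3 (least A(1,2) strain) and the oxygen entering anti to the C5–C6 ring bond, which puts C3 equatorial and CH2I axial, i.e. the trans ring fusion. The C8 methylene can form an iodonium ion reversibly but has no internal nucleophile.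

Step 13
Reactants: 17 ring-B iodomethyl δ-lactone ester
Product: 18 ring-B δ-lactone with C8a as lactone carbonyl, CO2CH3 at C4a (both epimers) and CH3 at C4; (1S,4S,5R,9R,1′R)
Conditions: Bu3SnH (0.3 M), AIBN (cat.), toluene, 80 °C
Reagents that add atoms: none
Why: Radical chain deiodination; the high stannane concentration outruns transannular addition of the primary radical to the C8 alkene and a 1,2-acyloxy shift, and no stereocentre is involved.

Step 14
Reactants: 18 ring-B δ-lactone ester
Product: 19 ring-B thionolactone (C8a=S) with CO2CH3 at C4a, in equilibrium with its ene-thiol; (1S,4S,5R,9R,1′R)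
Conditions: Lawesson's reagent (0.6 equiv), toluene, 90 °C
Reagents that add atoms: Lawesson's reagent, COc1ccc(cc1)P1(=S)SP(=S)(S1)c1ccc(OC)cc1
Why: Thionation through the oxathiaphosphetane (Wittig-like); the s-cis lactone carbonyl reacts well below the temperature the acyclic methyl ester needs, and the product is stabilised as the conjugated ene-thiol.

Step 15
Reactants: 19 ring-B thionolactone ester
Product: 20 ring-B ketene O,S-acetal, C4a(CO2CH3)=C8a(SCH3)–O; (1S,4S,5R,9R,1′S)
Conditions: MeI, K2CO3, acetone, rt
Reagents that add atoms: iodomethane, CI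
Why: S-Alkylation of the soft ene-thiolate gives the cyclic ketene O,S-acetal. C4a becomes sp2, so the epimers converge; the label at C1′ changes only because the priority of C4a changes.

Step 16
Reactants: 20 ring-B ketene O,S-acetal ester; 21 dimethyl 3-oxopentanedioate
Product: 23 ring-A dimethyl 5,7-dihydroxy-6,8-dicarboxylate of the full tetracycle; (1S,4S,5R,9R,1′S), via substitution adduct 22 (not isolated)
Conditions: 21 (1.5 equiv), NaH (3.5 equiv), THF, 0 °C → rt; then 20, 65 °C; aq. HCl
Reagents that add atoms: none
Why: Proposed new method: the more reactive carbanion terminus of the disodium salt of 21 adds to C8a of the push–pull acrylate 20, the resulting ester enolate expels methanethiolate and restores the C4a=C8a double bond to give 22 with the new C8–C8a bond, and deprotonation of the remaining CH2 then lets it attack the C4a ester carbonyl, lose methoxide and enolise twice to the arene. The closest known reaction types are the addition–elimination of 1,3-dicarbonyl carbanions on α-oxo ketene dithioacetals followed by [3+3] benzannulation, and the classical condensation of malonates with 3-oxoglutarates to phloroglucinol carboxylates. Ring A closes by a Dieckmann-type enolate acylation, 6-exo-trig at the ester carbonyl (C5–C6). No stereocentre is formed, and C4, C5 and C1′ are not touched: C1′–H is benzylic and allylic but cross-conjugated to the ester, hence only weakly acidic, and NaH with sodium enolates should not epimerise it. The step needs thiolate and not the tertiary ring alkoxide to leave, which the leaving-group ability secures (thiol pKa about 10 against about 18 for the alcohol), and any ring opening would be reversible whereas thiolate loss is not. It needs C- and not O-acylation in the closure; a pyranone from O-attack would be reopened by methoxide, while the phenoxide of 23 is a thermodynamic sink. Ester exchange is degenerate because every ester is a methyl ester.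

Step 17
Reactants: 23 ring-A diester diphenol
Product: 24 5,7-bis(allyloxy) diester
Conditions: allyl bromide, K2CO3, DMF, 50 °C
Reagents that add atoms: allyl bromide, C=CCBr
Why: Williamson O-alkylation of the two hydrogen-bonded phenols; every ring carbon is substituted, so C-allylation cannot compete. The ethers block quinone methide formation in the next step.

Step 18
Reactants: 24 5,7-bis(allyloxy) diester
Product: 25 5,7-bis(allyloxy)-6,8-bis(hydroxymethyl) compound
Conditions: LiAlH4, THF, 0 °C → rt; NaOH/H2O work-up; used crude
Reagents that add atoms: none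
Why: Hydride reduction of both aryl esters to benzylic alcohols; with the phenols capped no phenoxide can expel the benzylic oxygen, so over-reduction to methyl is shut off. The trialkoxybenzylic diol is acid-labile and is therefore not chromatographed.

Step 19
Reactants: 25 bis(allyloxy) diol
Product: 26 5,7-bis(allyloxy)-6,8-dicarbaldehyde
Conditions: activated MnO2 (excess), CH2Cl2, rt
Reagents that add atoms: none
Why: Neutral heterogeneous oxidation of electron-rich benzylic alcohols to aldehydes; the alkenes and C1′–H are not affected.

Step 20
Reactants: 26 bis(allyloxy) dialdehyde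
Product: 27 target CNP0253700.1, 5,7-dihydroxy-6,8-dicarbaldehyde; (1S,4S,5R,9R,1′S)
Conditions: Pd(PPh3)4 (5 mol %), K2CO3, MeOH, rt; pH 4 buffer
Reagents that add atoms: none
Why: Zerovalent palladium ionises the aryl allyl ethers (the formyl-flanked phenoxide is a good leaving group) and methoxide traps the π-allyl complex. Nothing acidic is used, so the methylidenecyclobutane and the tertiary aryl ether survive.

## Compound list

1 | 2-cyclohexen-1-one | O=C1C=CCCC1 | starting material
2 | isobutene | C=C(C)C | starting material
3 | (1S,6S)-7,7-dimethylbicyclo[4.2.0]octan-2-one | O=C1CCC[C@H]2[C@@H]1CC2(C)C | intermediate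
4 | (1S,6S)-7,7-dimethylbicyclo[4.2.0]oct-2-en-2-yl trifluoromethanesulfonate | FC(F)(F)S(=O)(=O)OC1=CCC[C@H]2[C@@H]1CC2(C)C | intermediate
5 | (1S,6S)-2,7,7-trimethylbicyclo[4.2.0]oct-2-ene | CC1=CCC[C@H]2[C@@H]1CC2(C)C | intermediate
6 | 3-[(1S,4S)-4-acetyl-2,2-dimethylcyclobutyl]propanoic acid (cis, not isolated) | OC(=O)CC[C@H]2[C@@H](C(C)=O)CC2(C)C | intermediate
7 | 3-[(1S,4R)-4-acetyl-2,2-dimethylcyclobutyl]propanoic acid (trans) | OC(=O)CC[C@H]2[C@H](C(C)=O)CC2(C)C | intermediate
8 | 3-[(1S,4R)-4-acetyl-2,2-dimethylcyclobutyl]-N-methoxy-N-methylpropanamide | CON(C)C(=O)CC[C@H]2[C@H](C(C)=O)CC2(C)C | intermediate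
9 | 1-[(1R,2S)-2-{3-[methoxy(methyl)amino]-3-oxopropyl}-3,3-dimethylcyclobutyl]ethenyl trifluoromethanesulfonate | CON(C)C(=O)CC[C@H]2[C@H](C(=C)OS(=O)(=O)C(F)(F)F)CC2(C)C | intermediate
10 | 3-[(1S,4R)-2,2-dimethyl-4-(penta-1,4-dien-2-yl)cyclobutyl]-N-methoxy-N-methylpropanamide | CON(C)C(=O)CC[C@H]2[C@H](C(=C)CC=C)CC2(C)C | intermediate
11 | 5-[(1S,4R)-2,2-dimethyl-4-(penta-1,4-dien-2-yl)cyclobutyl]pent-1-en-3-one | C=CC(=O)CC[C@H]2[C@H](C(=C)CC=C)CC2(C)C | intermediate
12 | (1S,5Z,9R)-11,11-dimethyl-8-methylidenebicyclo[7.2.0]undec-5-en-4-one | C=C1C/C=C\C(=O)CC[C@H]2[C@H]1CC2(C)C | intermediate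
13 | dimethyl 2-benzylidenepropanedioate | COC(=O)C(=Cc1ccccc1)C(=O)OC | starting material
14 | lithium (1S,9R)-11,11-dimethyl-8-methylidenebicyclo[7.2.0]undec-4-en-4-olate, ring-cis enolate (not isolated) | C=C1CC/C=C(/[O-])CC[C@H]2[C@H]1CC2(C)C.[Li+] | intermediate
15 | dimethyl 2-[(R)-[(1S,5R,9R)-11,11-dimethyl-8-methylidene-4-oxobicyclo[7.2.0]undecan-5-yl](phenyl)methyl]propanedioate | C=C1CC[C@H]([C@@H](c3ccccc3)C(C(=O)OC)C(=O)OC)C(=O)CC[C@H]2[C@H]1CC2(C)C | intermediate
16 | dimethyl 2-[(R)-[(1S,5R,9R)-11,11-dimethyl-4,8-dimethylidenebicyclo[7.2.0]undecan-5-yl](phenyl)methyl]propanedioate | C=C1CC[C@H]([C@@H](c3ccccc3)C(C(=O)OC)C(=O)OC)C(=C)CC[C@H]2[C@H]1CC2(C)C | intermediate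
17 | ring-B δ-lactone, C4 CH2I, C4a CO2CH3 (epimers at C4a), (1S,4S,5R,9R,1′R) | C=C1CC[C@@H]2[C@@H](c3ccccc3)C(C(=O)OC)C(=O)O[C@@]2(CI)CC[C@H]2[C@H]1CC2(C)C | intermediate
18 | ring-B δ-lactone, C4 CH3, C4a CO2CH3 (epimers at C4a), (1S,4S,5R,9R,1′R) | C=C1CC[C@@H]2[C@@H](c3ccccc3)C(C(=O)OC)C(=O)O[C@@]2(C)CC[C@H]2[C@H]1CC2(C)C | intermediate
19 | ring-B thionolactone, C4a CO2CH3, (1S,4S,5R,9R,1′R) | C=C1CC[C@@H]2[C@@H](c3ccccc3)C(C(=O)OC)C(=S)O[C@@]2(C)CC[C@H]2[C@H]1CC2(C)C | intermediate
20 | ring-B ketene O,S-acetal, C4a(CO2CH3)=C8a(SCH3), (1S,4S,5R,9R,1′S) | C=C1CC[C@@H]2[C@@H](c3ccccc3)C(C(=O)OC)=C(SC)O[C@@]2(C)CC[C@H]2[C@H]1CC2(C)C | intermediate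
21 | dimethyl 3-oxopentanedioate | COC(=O)CC(=O)CC(=O)OC | starting material
22 | substitution adduct, C8a bearing CH(CO2CH3)C(=O)CH2CO2CH3 (not isolated) | C=C1CC[C@@H]2[C@@H](c3ccccc3)C(C(=O)OC)=C(C(C(=O)OC)C(=O)CC(=O)OC)O[C@@]2(C)CC[C@H]2[C@H]1CC2(C)C | intermediate
23 | tetracyclic dimethyl 5,7-dihydroxy-6,8-dicarboxylate, (1S,4S,5R,9R,1′S) | C=C1CC[C@@H]2[C@@H](c3ccccc3)c3c(O)c(C(=O)OC)c(O)c(C(=O)OC)c3O[C@@]2(C)CC[C@H]2[C@H]1CC2(C)C | intermediate
24 | 5,7-bis(allyloxy) dimethyl 6,8-dicarboxylate | C=C1CC[C@@H]2[C@@H](c3ccccc3)c3c(OCC=C)c(C(=O)OC)c(OCC=C)c(C(=O)OC)c3O[C@@]2(C)CC[C@H]2[C@H]1CC2(C)C | intermediate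
25 | 5,7-bis(allyloxy)-6,8-bis(hydroxymethyl) compound | C=C1CC[C@@H]2[C@@H](c3ccccc3)c3c(OCC=C)c(CO)c(OCC=C)c(CO)c3O[C@@]2(C)CC[C@H]2[C@H]1CC2(C)C | intermediate
26 | 5,7-bis(allyloxy)-6,8-dicarbaldehyde | C=C1CC[C@@H]2[C@@H](c3ccccc3)c3c(OCC=C)c(C=O)c(OCC=C)c(C=O)c3O[C@@]2(C)CC[C@H]2[C@H]1CC2(C)C | intermediate
27 | CNP0253700.1, 5,7-dihydroxy-6,8-dicarbaldehyde, (1S,4S,5R,9R,1′S) | C=C1CC[C@@H]2[C@@H](c3ccccc3)c3c(O)c(C=O)c(O)c(C=O)c3O[C@@]2(C)CC[C@H]2[C@H]1CC2(C)C | target

## Step count and weak points

Total: 20 steps. Longest linear sequence: 20 steps (1 → 27); 13 and 21 enter as bought.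

**Step 16 (key step).** The push–pull alkene of 20 carries only one acceptor, so conjugate addition of a stabilised carbanion may be too slow. Self-condensation of 21, O-acylation to a pyranone, or demethylation of esters by thiolate at reflux could then take over. Fallback with known chemistry, from 19 back to 23: 21 is brominated with NBS to dimethyl 2-bromo-3-oxopentanedioate F1. Thionolactone 19 is S-alkylated with it (K2CO3, acetone) to the S-substituted ketene O,S-acetal F2. Eschenmoser sulfide contraction (PPh3, Et3N, MeCN, 60 °C) forms the C8–C8a bond intramolecularly through the thiirane and gives the exocyclic vinylogous carbonate F3, the alkene tautomer of 22, as an isolated compound. NaOMe in MeOH then effects the Dieckmann closure and aromatisation to 23.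

**Step 9.** Oligomerisation by cross-metathesis may beat closure of the strained nine-membered ring, and ruthenium hydrides may move the skipped diene into conjugation. Fallback, from 10 back to 12: cross-metathesis of the monosubstituted alkene of 10 with vinylboronic acid pinacol ester gives the (E)-alkenylboronate F4. ICl followed by NaOMe (iododeboronation with inversion) gives the (Z)-alkenyl iodide F5. i-Bu2AlH reduces the amide to aldehyde F6. An intramolecular Nozaki–Hiyama–Kishi reaction (CrCl2, NiCl2 cat., DMSO/THF, high dilution) closes C4–C5 to the cyclic allylic alcohol F7 (both C4 epimers), which MnO2 oxidises to 12.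

**Step 10.** Hydride may add 1,2 to the twisted medium-ring enone. The enolate may be attacked on the wrong face with respect to the remote cyclobutane, or with the wrong topicity at C1′, since both rest on the conformation of a flexible ring. Fallback, from 12 back to 15: 1,4-hydrosilylation (Et3SiH, RhCl(PPh3)3 cat.) gives the triethylsilyl enol ether F8. A Mukaiyama–Michael addition to 13 follows, catalysed by Cu(OTf)2 with a C2-symmetric bis(oxazoline) (divalent copper, (CF3)2CHOH as silyl acceptor). The catalyst then fixes the acceptor face and hence C1′, through an open transition state. Epimers at C5 can be equilibrated with base before step 11.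

**Step 12.** The oxygen may enter from the other face and give the cis-fused C4 epimer, or the C8 alkene may attack the iodonium ion across the ring.

**Step 14.** The methyl ester may be thionated along with the lactone, or the reagent may not discriminate at the temperature the lactone needs. Fallback, from 18 back to 19: Et3OBF4 alkylates the more basic lactone carbonyl, and a hindered amine base gives the cyclic ketene O,O-acetal F9. NaSH in EtOH then replaces ethoxide by sulfur and gives 19.

## Further compounds

F1 | step 16 | dimethyl 2-bromo-3-oxopentanedioate | COC(=O)C(Br)C(=O)CC(=O)OC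
F2 | step 16 | ring-B ketene O,S-acetal with S–CH(CO2CH3)C(=O)CH2CO2CH3 | C=C1CC[C@@H]2[C@@H](c3ccccc3)C(C(=O)OC)=C(SC(C(=O)OC)C(=O)CC(=O)OC)O[C@@]2(C)CC[C@H]2[C@H]1CC2(C)C
F3 | step 16 | exocyclic vinylogous carbonate, alkene tautomer of 22 | C=C1CC[C@@H]2[C@@H](c3ccccc3)C(C(=O)OC)C(=C(C(=O)OC)C(=O)CC(=O)OC)O[C@@]2(C)CC[C@H]2[C@H]1CC2(C)C
F4 | step 9 | (E)-alkenyl pinacolboronate of 10 | CON(C)C(=O)CC[C@H]2[C@H](C(=C)C/C=C/B3OC(C)(C)C(C)(C)O3)CC2(C)C
F5 | step 9 | (Z)-alkenyl iodide amide | CON(C)C(=O)CC[C@H]2[C@H](C(=C)C/C=C\I)CC2(C)C
F6 | step 9 | (Z)-alkenyl iodide aldehyde | O=CCC[C@H]2[C@H](C(=C)C/C=C\I)CC2(C)C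
F7 | step 9 | (1S,5Z,9R)-11,11-dimethyl-8-methylidenebicyclo[7.2.0]undec-5-en-4-ol | C=C1C/C=C\C(O)CC[C@H]2[C@H]1CC2(C)C
F8 | step 10 | triethylsilyl enol ether of the C4 ketone (ring-cis) | C=C1CC/C=C(/O[Si](CC)(CC)CC)CC[C@H]2[C@H]1CC2(C)C
F9 | step 14 | ring-B ketene O,O-acetal, C8a OCH2CH3 | C=C1CC[C@@H]2[C@@H](c3ccccc3)C(C(=O)OC)=C(OCC)O[C@@]2(C)CC[C@H]2[C@H]1CC2(C)C
A1 | alternative 1 | C6 phenylsulfonyl bis(methoxymethyl) ether of the deformyl target | C=C1C[C@@H](S(=O)(=O)c3ccccc3)[C@@H]2[C@@H](c3ccccc3)c3c(OCOC)cc(OCOC)cc3O[C@@]2(C)CC[C@H]2[C@H]1CC2(C)C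
A2 | alternative 1 | open-chain sulfone allylic bromide | O=S(=O)(c1ccccc1)C[C@@H]2[C@@H](c3ccccc3)c3c(OCOC)cc(OCOC)cc3O[C@@]2(C)CC[C@H]2[C@H](C(=C)CBr)CC2(C)C
A3 | alternative 2 | protected deformyl C8 ketone with trans-fused cyclobutane | O=C1CC[C@@H]2[C@@H](c3ccccc3)c3c(OCOC)cc(OCOC)cc3O[C@@]2(C)CC[C@H]2[C@H]1CC2(C)C
A4 | alternative 2 | ring-B-fused (Z)-cyclonon-2-enone | O=C1CC[C@@H]2[C@@H](c3ccccc3)c3c(OCOC)cc(OCOC)cc3O[C@@]2(C)CC/C=C\1
A5 | alternative 3 | bis(methoxymethyl) ether of the deformyl target | C=C1CC[C@@H]2[C@@H](c3ccccc3)c3c(OCOC)cc(OCOC)cc3O[C@@]2(C)CC[C@H]2[C@H]1CC2(C)C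
A6 | alternative 3 | C5 vinyl chroman with C8 alkenyl triflate | C=C[C@@H]2[C@@H](c3ccccc3)c3c(OCOC)cc(OCOC)cc3O[C@@]2(C)CC[C@H]2[C@H](C(=C)OS(=O)(=O)C(F)(F)F)CC2(C)C
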